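## The problem

Guanipiperazine A (26) is a guanine joined through C8 to ring A of a 14-membered cyclophane. Ring A is bridged 1,3 and carries a free phenol between the guanine and the diaryl ether oxygen. Ring B is a para-phenylene. The two rings are tied by the ether oxygen and, through their benzylic CH2 groups, by C5 and C2 of a cis-(2S,5S)-piperazine.

Fourteen ring atoms are too few for a relaxed para-phenylene. Any closure that bonds to a finished, flat ring B (the aryl ether bond or a benzylic C–C bond) must bend that ring in its transition state while oligomerisation competes.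

The two stereocentres are the α-carbons of two L-amino acids. They sit 1,4 across the piperazine, too far apart for one to direct the other reliably, so each is set independently and guarded at the amino ester and diketopiperazine stages, where epimerisation is still possible.

The guanine is polar, poorly soluble and rich in NH groups and should come last. The secondary amines need masking, and the electron-rich ring A will not stand strong oxidants.

Ring A helps in one way: the only free position ortho to the phenol is the carbon that must carry C8, so an ortho-selective formylation needs no further directing group.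

Ring B makes the key step possible. It bears only an oxygen and a CH2 group, para to one another, and four CH positions. That is the benzene formed when a 2-pyrone with the oxygen at C5 adds a terminal propargyl group across C3 and C6 and loses CO2.

## Retrosynthesis

**Guanine.** Cutting C8–N7 and C8–N9 of 26 (protected as the di-Boc compound 25) gives salicylaldehyde 21 and 2,5,6-triaminopyrimidin-4(3H)-one 22. The neighbouring cut, the C8–aryl bond, would need a protected 8-halopurine and a metalated phenol flanked on both sides. The imidazole cut uses a cheap pyrimidine and puts the insoluble heterocycle in the penultimate step. The forward reaction must condense the aldehyde with the 5-amino group, close the aminal and dehydrogenate it without harming the Boc groups or the phenol.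

**Formyl group and protecting groups.** Removing the formyl carbon of 21 gives phenol 20. Para and the second ortho position are occupied, so a magnesium-mediated ortho-formylation can only give 21. Phenol 20 comes from the benzyl-protected macrocycle 18 in one operation, hydrogenolysis in the presence of Boc2O. The exchange is needed because the ring closure requires groups that survive 200 °C, which tertiary benzyl carbamates and a benzyl ether do and Boc groups do not.

**Ring B and the macrocycle (key cut).** In 18 two parallel bonds of ring B are cut: the bond from the CH2-bearing carbon to one ortho carbon, and the bond between the ortho and meta carbons on the other side. With a bridge of CO2 added back, this gives bicyclic lactone 17 and then pyrone alkyne 16. Cutting the aryl ether C–O bond or a benzylic bond instead would force the bend of ring B into a bond-forming transition state. Here the ring closes while ring B is still a non-planar bicyclooctadiene and becomes aromatic only by irreversible loss of CO2. Precursor 16 is acyclic apart from its piperazine and already has both stereocentres. The forward reaction must deliver the substituted alkyne carbon to pyrone C3 and the terminal carbon to C6.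

**Pyronyl ether.** Cutting the bond between pyrone C5 and the phenol oxygen of 16 leads to phenol 13 and 5-bromo-2H-pyran-2-one 14, joined by copper-catalysed C–O coupling to give 15. The pyrone must come after the hydride reduction that makes the piperazine, so the alkyne is already present at the coupling. A free terminal alkyne would form copper acetylides and couple with itself or with 14. It is therefore masked as the triethylsilyl alkyne 13 (from 11, by way of the bis-silyl compound 12) and unmasked under buffered fluoride (15 to 16). These two operations are the price of a clean etherification.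

**Piperazine.** The carbamates of 11 come from diamine 10, and the four C–N single bonds of 10 from the two lactams of diketopiperazine 9. Cutting the two amide bonds of 9 gives, through the amine salt 8, dipeptide 7, and from it the ring A amino ester 4 (coupled as its salt 6) and commercial N-Boc-L-propargylglycine 5. A diketopiperazine from two L-amino acids fixes the cis relationship by construction. The reduction must be done with LiAlH4, because borane would hydroborate the alkyne.

**Ring A amino acid.** Amino ester 4 is cut at Cα–Cβ at the alkene oxidation level to give dehydroamino ester 3, and from it commercial 4-(benzyloxy)-3-hydroxybenzaldehyde 1 and phosphonoglycinate 2. Compound 1 already has the two ring A oxygens differentiated, which a route from L-DOPA or L-tyrosine would have to achieve in extra steps. The stereocentre is set by catalyst-controlled hydrogenation before any alkyne is present.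

## Roads not taken

**Alternative 1:** The cut is the benzylic bond between ring B and piperazine C2, at the alkene level. An open-chain diaryl ether A2, with a ring B aldehyde and a phosphonoglycine amide on the ring A amino acid, would be closed by intramolecular Horner–Wadsworth–Emmons olefination (LiCl, DBU, high dilution) to the 14-membered (Z)-dehydroamino ester A1.
- Merits: the diaryl ether is made early and intermolecularly, the olefination is a dependable macrocyclisation with no regiochemical question, and no masked alkyne is needed.
- Weak points: ring B is flat when the ring closes, so the bend is paid in the olefination transition state of a ring that also holds a planar enamide and a secondary amide. The second stereocentre must then be set by hydrogenating A1, where the catalyst must bind an enamide inside a strained ring whose own facial bias may oppose it. After that the amine must be freed and closed across the ring onto the ester, both lactams reduced and the ring A methyl ether cleaved.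
- Comparison: reaction for reaction this road is the more reliable. The chosen plan sets against it that both stereocentres are secure before the ring closes, that the macrocycle is formed at the piperazine oxidation level, and that the strain is paid by loss of CO2. The step counts are similar.

**Alternative 2:** The cut is through C8–N7 and C8–N9. The macrocyclic salicylaldehyde (the same compound as 21) condenses with the triaminopyrimidinone and the dihydropurine is dehydrogenated to the di-Boc guanine A3, identical with 25.
- Merits: the purine arrives last from a cheap pyrimidine, and the site of the formyl group is dictated by ring A.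
- Weak points: as a strategy it leaves the cyclophane unsolved, and the condensation can stall at the hydrogen-bonded salicylidene imine.
- Comparison: this road is absorbed, not rejected, since steps 12 and 13 are this endgame. The difference is the source of the macrocycle. Copper-mediated macro-etherification of a reduced diketopiperazine from two cheap aromatic amino acids is the better-established way to this ring and needs no pyrone or masked alkyne. The chosen plan sets against it a closure without metal or base at the strained stage, driven by gas loss, and keeps the etherification as the reserve for step 10.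

**Alternative 3:** The cut is the bond between piperazine C5 and the ring A benzylic carbon. The bis-lactim ether A5 of a glycine-containing diketopiperazine, carrying ring B, the diaryl ether and a ring A benzylic bromide, would be lithiated at the glycine carbon with LiN(iPr)2 and alkylated intramolecularly to the macrocyclic (2S,5S) bis-lactim ether A4.
- Merits: one step makes a C–C bond, the macrocycle and the second stereocentre; only one chiral amino acid is bought; the tether can deliver the electrophile only to the face that gives the cis isomer.
- Weak points: open-chain bis-lactim ether alkylation prefers the face opposite the existing substituent, so the tether must overrule that preference while closing a strained ring. The benzylic bromide para to an alkoxy group is labile and invites intermolecular alkylation. The proton at C2 is also acidic, so the base can erode the stereocentre that is meant to control the other. The product must still be taken to the piperazine and demethylated.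
- Comparison: in economy of chirality and in bonds made by the key step this road is at least equal. The chosen plan sets against it two stereocentres of independent origin that the key step cannot touch, a neutral thermal closure, and four steps from the key product to the target.

Key step: step 10

Remark on the chemistry: 22 is commercial as its sulfate and is taken as the free base, liberated just before use; 5 is the commercial N-Boc derivative of L-propargylglycine; the guanine of 26 is drawn as its 1H,7H lactam tautomer.

**Step 1**
Reactants: 1 4-(benzyloxy)-3-hydroxybenzaldehyde; 2 methyl 2-[(tert-butoxycarbonyl)amino]-2-(dimethoxyphosphoryl)acetate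
Product: 3 methyl (2Z)-3-[4-(benzyloxy)-3-hydroxyphenyl]-2-[(tert-butoxycarbonyl)amino]prop-2-enoate
Conditions: DBU (2.2 equiv), CH2Cl2, 0 °C → rt
Reagents that add atoms: none
Why: Horner–Wadsworth–Emmons olefination with a phosphonoglycinate, which should give mainly the (Z)-dehydroamino ester; the phenoxide formed from the meta hydroxyl (hence the second equivalent of base) is not conjugated with the aldehyde and should not slow the reaction much.

**Step 2**
Reactants: 3 methyl (2Z)-3-[4-(benzyloxy)-3-hydroxyphenyl]-2-[(tert-butoxycarbonyl)amino]prop-2-enoate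
Product: 4 methyl (2S)-3-[4-(benzyloxy)-3-hydroxyphenyl]-2-[(tert-butoxycarbonyl)amino]propanoate
Conditions: [Rh(cod)((S,S)-Et-DuPHOS)]BF4 (1 mol %), H2 (4 bar), MeOH, rt
Reagents that add atoms: none
Why: Rhodium–bisphospholane asymmetric hydrogenation of an N-acyl dehydroamino ester; the (S,S)-ligand should set the (S) centre (later C5 of the piperazine) by catalyst control, and rhodium leaves the benzyl ether intact.

**Step 3**
Reactants: 4 methyl (2S)-3-[4-(benzyloxy)-3-hydroxyphenyl]-2-[(tert-butoxycarbonyl)amino]propanoate; 5 (2S)-2-[(tert-butoxycarbonyl)amino]pent-4-ynoic acid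
Product: 7 methyl (2S)-3-[4-(benzyloxy)-3-hydroxyphenyl]-2-{[(2S)-2-[(tert-butoxycarbonyl)amino]pent-4-ynoyl]amino}propanoate, via amino ester hydrochloride 6 (not isolated)
Conditions: 4 M HCl in 1,4-dioxane, rt; evaporate; then 5, EDC·HCl, HOBt, iPr2NEt, CH2Cl2/DMF, 0 °C → rt
Reagents that add atoms: none
Why: Acidolysis of the Boc group followed by carbodiimide/HOBt amide coupling; the urethane-protected acid 5 should not racemise through an oxazolone, and the free phenol is acylated far more slowly than the amine.

**Step 4**
Reactants: 7 methyl (2S)-3-[4-(benzyloxy)-3-hydroxyphenyl]-2-{[(2S)-2-[(tert-butoxycarbonyl)amino]pent-4-ynoyl]amino}propanoate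
Product: 9 (3S,6S)-3-{[4-(benzyloxy)-3-hydroxyphenyl]methyl}-6-(prop-2-yn-1-yl)piperazine-2,5-dione, via dipeptide amine formate 8 (not isolated)
Conditions: HCO2H, rt; evaporate; then sec-butanol/toluene (4:1), reflux
Reagents that add atoms: none
Why: Boc removal and thermal cyclisation of a dipeptide ester amine to the diketopiperazine in a weakly acidic medium, which avoids base and so epimerisation; the cis relationship follows from the two L-configured centres.

**Step 5**
Reactants: 9 (3S,6S)-3-{[4-(benzyloxy)-3-hydroxyphenyl]methyl}-6-(prop-2-yn-1-yl)piperazine-2,5-dione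
Product: 10 2-(benzyloxy)-5-{[(2S,5S)-5-(prop-2-yn-1-yl)piperazin-2-yl]methyl}phenol
Conditions: LiAlH4 (excess), THF, reflux; aq. NaOH work-up
Reagents that add atoms: none
Why: Hydride reduction of both lactams of a diketopiperazine to the piperazine; phenol and terminal alkyne are only deprotonated (phenoxide and acetylide resist hydride), whereas borane would add to the alkyne, and the stereocentres are retained.

**Step 6**
Reactants: 10 2-(benzyloxy)-5-{[(2S,5S)-5-(prop-2-yn-1-yl)piperazin-2-yl]methyl}phenol
Product: 11 dibenzyl (2S,5S)-2-{[4-(benzyloxy)-3-hydroxyphenyl]methyl}-5-(prop-2-yn-1-yl)piperazine-1,4-dicarboxylate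
Conditions: N-(benzyloxycarbonyloxy)succinimide (2.4 equiv), Et3N, CH2Cl2, rt
Reagents that add atoms: N-(benzyloxycarbonyloxy)succinimide, O=C(OCc1ccccc1)ON1C(=O)CCC1=O
Why: Carbamate formation with an active carbonate that acylates amines in preference to the phenol; tertiary benzyl carbamates are chosen because they withstand 200 °C and later fall together with the benzyl ether.

**Step 7**
Reactants: 11 dibenzyl (2S,5S)-2-{[4-(benzyloxy)-3-hydroxyphenyl]methyl}-5-(prop-2-yn-1-yl)piperazine-1,4-dicarboxylate
Product: 13 dibenzyl (2S,5S)-2-{[4-(benzyloxy)-3-hydroxyphenyl]methyl}-5-[3-(triethylsilyl)prop-2-yn-1-yl]piperazine-1,4-dicarboxylate, via O,C-bis(triethylsilyl) compound 12 (not isolated)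
Conditions: LiN(SiMe3)2 (2.3 equiv), THF, −78 °C; Et3SiCl (2.5 equiv), −78 → 0 °C; then K2CO3 (cat.), MeOH, 0 °C
Reagents that add atoms: chlorotriethylsilane, CC[Si](Cl)(CC)CC
Why: Deprotonation of phenol and alkyne with silylation of both, then selective methanolysis of the aryl silyl ether, which the alkynylsilane survives; the silyl cap keeps the alkyne from forming copper acetylides (Glaser or Castro–Stephens-type coupling) in step 8.

**Step 8**
Reactants: 13 dibenzyl (2S,5S)-2-{[4-(benzyloxy)-3-hydroxyphenyl]methyl}-5-[3-(triethylsilyl)prop-2-yn-1-yl]piperazine-1,4-dicarboxylate; 14 5-bromo-2H-pyran-2-one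
Product: 15 dibenzyl (2S,5S)-2-({4-(benzyloxy)-3-[(6-oxo-6H-pyran-3-yl)oxy]phenyl}methyl)-5-[3-(triethylsilyl)prop-2-yn-1-yl]piperazine-1,4-dicarboxylate
Conditions: CuI (20 mol %), N,N-dimethylglycine (40 mol %), Cs2CO3, 1,4-dioxane, 80 °C
Reagents that add atoms: none
Why: Ullmann-type copper-catalysed C–O coupling of a phenol with a vinylic bromide, promoted by an amino acid ligand; sparingly soluble Cs2CO3 in dioxane keeps the phenoxide concentration low, which should limit conjugate addition to the pyrone, and carbamates, benzyl ether and silylalkyne are inert.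

**Step 9**
Reactants: 15 dibenzyl (2S,5S)-2-({4-(benzyloxy)-3-[(6-oxo-6H-pyran-3-yl)oxy]phenyl}methyl)-5-[3-(triethylsilyl)prop-2-yn-1-yl]piperazine-1,4-dicarboxylate
Product: 16 dibenzyl (2S,5S)-2-({4-(benzyloxy)-3-[(6-oxo-6H-pyran-3-yl)oxy]phenyl}methyl)-5-(prop-2-yn-1-yl)piperazine-1,4-dicarboxylate
Conditions: Bu4NF/AcOH (1:1, 1.2 equiv), THF, 0 °C → rt
Reagents that add atoms: none
Why: Fluoride-induced cleavage of the C(sp)–Si bond; the acetic acid buffer keeps the medium non-basic so that the pyrone lactone should not be opened.

**Step 10**
Reactants: 16 dibenzyl (2S,5S)-2-({4-(benzyloxy)-3-[(6-oxo-6H-pyran-3-yl)oxy]phenyl}methyl)-5-(prop-2-yn-1-yl)piperazine-1,4-dicarboxylate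
Product: 18 O-benzyl-N,N'-bis(benzyloxycarbonyl)piperazinomycin (protected 14-membered macrocycle), via bridged bicyclic lactone 17 (not isolated)
Conditions: 1,2-dichlorobenzene (0.002 M), 2,6-di-tert-butyl-4-methylphenol (cat.), 200 °C, sealed vessel, argon
Reagents that add atoms: none
Why: On heating, the pyrone acts as the diene (C3 to C6) towards the tethered alkyne in an intramolecular [4+2] cycloaddition, and the bridged lactone 17 then loses CO2 by retro-[4+2], which is irreversible and makes ring B aromatic. The closest known reaction type is the intramolecular 2-pyrone–alkyne Diels–Alder/decarboxylation used to build bent para-bridged cyclophane arenes. Ring B closes as a six-membered carbocycle through the two new bonds, pyrone C3 to the internal alkyne carbon and pyrone C6 to the terminal alkyne carbon. The 14-membered ring closes through the same bonds in the bridging mode, the tether running from the C5 oxygen to the substituted alkyne carbon, and it does so while ring B is still a non-planar bicyclooctadiene, so the bend of the para-phenylene is paid for by loss of CO2 and not in a bond-forming transition state. No stereocentre is created in 18: the two bridgehead carbons of 17 are flattened on aromatisation, so either face of the pyrone may react, and C2 and C5 of the piperazine are untouched. The selectivity needed is regiochemical, para against meta bridging: C6 is the electrophilic terminus of the pyrone and is flanked by the aryloxy-bearing C5, so the nucleophilic, unsubstituted alkyne CH should bond there and the substituted carbon at the unhindered C3, and a ten-atom tether is long enough not to overrule this preference. The two carbamates hold both side arms pseudoaxial on one face of the piperazine, which brings the reacting ends together; high dilution suppresses intermolecular cycloaddition; tertiary benzyl carbamates and the benzyl ether tolerate the temperature where Boc groups would not.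

**Step 11**
Reactants: 18 O-benzyl-N,N'-bis(benzyloxycarbonyl)piperazinomycin (protected 14-membered macrocycle)
Product: 20 N,N'-bis(tert-butoxycarbonyl)piperazinomycin, via piperazinomycin 19 (not isolated)
Conditions: H2 (1 atm), Pd/C (10 wt %), Boc2O (2.5 equiv), EtOAc/EtOH, rt
Reagents that add atoms: di-tert-butyl dicarbonate, CC(C)(C)OC(=O)OC(=O)OC(C)(C)C
Why: Hydrogenolysis of both benzyl carbamates and the benzyl ether with in situ capture of the freed secondary amines by Boc2O (one-pot transprotection); without base the phenol is not acylated, and diaryl ether and stereocentres are unaffected.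

**Step 12**
Reactants: 20 N,N'-bis(tert-butoxycarbonyl)piperazinomycin
Product: 21 N,N'-bis(tert-butoxycarbonyl)piperazinomycin carbaldehyde (formyl group ortho to the ring A phenol)
Conditions: MgCl2, Et3N, (CH2O)n, MeCN, reflux; aq. citric acid work-up
Reagents that add atoms: paraformaldehyde (as formaldehyde), C=O
Why: Magnesium-mediated ortho-formylation of a phenol (Casnati–Skattebøl reaction): the magnesium phenoxide delivers formaldehyde to the ortho carbon and a second formaldehyde oxidises the benzylic alkoxide; only one ortho position is free, ring B has no phenol, and Boc groups tolerate Et3N at reflux.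

**Step 13**
Reactants: 21 N,N'-bis(tert-butoxycarbonyl)piperazinomycin carbaldehyde (formyl group ortho to the ring A phenol); 22 2,5,6-triaminopyrimidin-4(3H)-one
Product: 25 N,N'-bis(tert-butoxycarbonyl)guanipiperazine A, via Schiff base 23 (not isolated), via 7,8-dihydropurine aminal 24 (not isolated)
Conditions: DMSO, 60 °C; then I2 (1.2 equiv), K2CO3 (2.5 equiv), rt → 50 °C
Reagents that add atoms: none
Why: Traube-type purine synthesis from an aldehyde: the most nucleophilic 5-amino group forms Schiff base 23, the 6-amino group adds to give aminal 24, and iodine under carbonate buffering dehydrogenates it to the imidazole ring (C8–N7 and C8–N9). All positions ortho and para to the phenol are substituted, so ring iodination is blocked, and the buffered medium spares the Boc groups.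

**Step 14**
Reactants: 25 N,N'-bis(tert-butoxycarbonyl)guanipiperazine A
Product: 26 guanipiperazine A
Conditions: CF3CO2H/CH2Cl2 (1:1), rt; then aq. NH3
Reagents that add atoms: none
Why: Acidolysis of both tert-butyl carbamates; diaryl ether, phenol and guanine are stable to trifluoroacetic acid, and neutralisation should give the free base with both (S) centres unchanged.

## Compound list

1 | 4-(benzyloxy)-3-hydroxybenzaldehyde | O=Cc1ccc(OCc2ccccc2)c(O)c1 | starting material
2 | methyl 2-[(tert-butoxycarbonyl)amino]-2-(dimethoxyphosphoryl)acetate (racemic) | COC(=O)C(NC(=O)OC(C)(C)C)P(=O)(OC)OC | starting material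
3 | methyl (2Z)-3-[4-(benzyloxy)-3-hydroxyphenyl]-2-[(tert-butoxycarbonyl)amino]prop-2-enoate | COC(=O)/C(NC(=O)OC(C)(C)C)=C/c1ccc(OCc2ccccc2)c(O)c1 | intermediate
4 | methyl (2S)-3-[4-(benzyloxy)-3-hydroxyphenyl]-2-[(tert-butoxycarbonyl)amino]propanoate | COC(=O)[C@H](Cc1ccc(OCc2ccccc2)c(O)c1)NC(=O)OC(C)(C)C | intermediate
5 | (2S)-2-[(tert-butoxycarbonyl)amino]pent-4-ynoic acid (N-Boc-L-propargylglycine) | OC(=O)[C@H](CC#C)NC(=O)OC(C)(C)C | starting material
6 | methyl (2S)-2-amino-3-[4-(benzyloxy)-3-hydroxyphenyl]propanoate hydrochloride | COC(=O)[C@H](Cc1ccc(OCc2ccccc2)c(O)c1)N.Cl | intermediate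
7 | methyl (2S)-3-[4-(benzyloxy)-3-hydroxyphenyl]-2-{[(2S)-2-[(tert-butoxycarbonyl)amino]pent-4-ynoyl]amino}propanoate | COC(=O)[C@H](Cc1ccc(OCc2ccccc2)c(O)c1)NC(=O)[C@H](CC#C)NC(=O)OC(C)(C)C | intermediate
8 | methyl (2S)-2-{[(2S)-2-aminopent-4-ynoyl]amino}-3-[4-(benzyloxy)-3-hydroxyphenyl]propanoate formate salt | COC(=O)[C@H](Cc1ccc(OCc2ccccc2)c(O)c1)NC(=O)[C@H](CC#C)N.OC=O | intermediate
9 | (3S,6S)-3-{[4-(benzyloxy)-3-hydroxyphenyl]methyl}-6-(prop-2-yn-1-yl)piperazine-2,5-dione | O=C1N[C@@H](CC#C)C(=O)N[C@H]1Cc1ccc(OCc2ccccc2)c(O)c1 | intermediate
10 | 2-(benzyloxy)-5-{[(2S,5S)-5-(prop-2-yn-1-yl)piperazin-2-yl]methyl}phenol | C#CC[C@H]1CN[C@H](CN1)Cc1ccc(OCc2ccccc2)c(O)c1 | intermediate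
11 | dibenzyl (2S,5S)-2-{[4-(benzyloxy)-3-hydroxyphenyl]methyl}-5-(prop-2-yn-1-yl)piperazine-1,4-dicarboxylate | C#CC[C@H]1CN(C(=O)OCc2ccccc2)[C@H](CN1C(=O)OCc1ccccc1)Cc1ccc(OCc2ccccc2)c(O)c1 | intermediate
12 | dibenzyl (2S,5S)-2-({4-(benzyloxy)-3-[(triethylsilyl)oxy]phenyl}methyl)-5-[3-(triethylsilyl)prop-2-yn-1-yl]piperazine-1,4-dicarboxylate | CC[Si](CC)(CC)C#CC[C@H]1CN(C(=O)OCc2ccccc2)[C@H](CN1C(=O)OCc1ccccc1)Cc1ccc(OCc2ccccc2)c(O[Si](CC)(CC)CC)c1 | intermediate
13 | dibenzyl (2S,5S)-2-{[4-(benzyloxy)-3-hydroxyphenyl]methyl}-5-[3-(triethylsilyl)prop-2-yn-1-yl]piperazine-1,4-dicarboxylate | CC[Si](CC)(CC)C#CC[C@H]1CN(C(=O)OCc2ccccc2)[C@H](CN1C(=O)OCc1ccccc1)Cc1ccc(OCc2ccccc2)c(O)c1 | intermediate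
14 | 5-bromo-2H-pyran-2-one | O=c1ccc(Br)co1 | starting material
15 | dibenzyl (2S,5S)-2-({4-(benzyloxy)-3-[(6-oxo-6H-pyran-3-yl)oxy]phenyl}methyl)-5-[3-(triethylsilyl)prop-2-yn-1-yl]piperazine-1,4-dicarboxylate | CC[Si](CC)(CC)C#CC[C@H]1CN(C(=O)OCc2ccccc2)[C@H](CN1C(=O)OCc1ccccc1)Cc1ccc(OCc2ccccc2)c(Oc2ccc(=O)oc2)c1 | intermediate
16 | dibenzyl (2S,5S)-2-({4-(benzyloxy)-3-[(6-oxo-6H-pyran-3-yl)oxy]phenyl}methyl)-5-(prop-2-yn-1-yl)piperazine-1,4-dicarboxylate | C#CC[C@H]1CN(C(=O)OCc2ccccc2)[C@H](CN1C(=O)OCc1ccccc1)Cc1ccc(OCc2ccccc2)c(Oc2ccc(=O)oc2)c1 | intermediate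
17 | bridged lactone cycloadduct: as 18, but ring B is a 2-oxabicyclo[2.2.2]octa-5,7-dien-3-one bearing the ring A oxygen at C7 and the piperazine CH2 at C5; configuration of the bridgeheads C1 and C4 not defined (either face), lost with CO2 | c1ccc(cc1)COc1ccc2cc1OC5=CC6C(=O)OC5C=C6C[C@H]1CN(C(=O)OCc3ccccc3)[C@H](CN1C(=O)OCc1ccccc1)C2 | intermediate
18 | O-benzyl-N,N'-bis(benzyloxycarbonyl)piperazinomycin: 14-membered macrocycle; dibenzyl (2S,5S)-piperazine-1,4-dicarboxylate whose C2 bears the CH2 of ring B (1,4-phenylene) and whose C5 bears the CH2 of ring A; the ring B oxygen is bound to ring A meta to that CH2 and ortho to the ring A benzyloxy group | c1ccc(cc1)COc1ccc2cc1Oc1ccc(cc1)C[C@H]1CN(C(=O)OCc3ccccc3)[C@H](CN1C(=O)OCc1ccccc1)C2 | intermediate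
19 | piperazinomycin: as 18 with free NH at both nitrogens and free phenol on ring A, (2S,5S) | Oc1ccc2cc1Oc1ccc(cc1)C[C@H]1CN[C@H](CN1)C2 | intermediate
20 | N,N'-bis(tert-butoxycarbonyl)piperazinomycin, (2S,5S) | Oc1ccc2cc1Oc1ccc(cc1)C[C@H]1CN(C(=O)OC(C)(C)C)[C@H](CN1C(=O)OC(C)(C)C)C2 | intermediate
21 | N,N'-bis(tert-butoxycarbonyl)piperazinomycin carbaldehyde: 20 with CHO on ring A ortho to the phenol (the position not bearing the aryl ether), (2S,5S) | O=Cc1cc2cc(c1O)Oc1ccc(cc1)C[C@H]1CN(C(=O)OC(C)(C)C)[C@H](CN1C(=O)OC(C)(C)C)C2 | intermediate
22 | 2,5,6-triaminopyrimidin-4(3H)-one | Nc1nc(N)c(N)c(=O)[nH]1 | starting material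
23 | Schiff base: (E)-imine of 21 with the 5-amino group of 22 | Nc1nc(N)c(/N=C/c2cc3cc(c2O)Oc2ccc(cc2)C[C@H]2CN(C(=O)OC(C)(C)C)[C@H](CN2C(=O)OC(C)(C)C)C3)c(=O)[nH]1 | intermediate
24 | 7,8-dihydropurine aminal: 2-amino-8-aryl-7,8-dihydro-1H-purin-6(9H)-one, aryl = ring A of 21; C8 configuration not defined, lost on oxidation | Nc1nc2NC(c3cc4cc(c3O)Oc3ccc(cc3)C[C@H]3CN(C(=O)OC(C)(C)C)[C@H](CN3C(=O)OC(C)(C)C)C4)Nc2c(=O)[nH]1 | intermediate
25 | N,N'-bis(tert-butoxycarbonyl)guanipiperazine A: 20 with guanin-8-yl on ring A ortho to the phenol, (2S,5S) | Nc1nc2nc(-c3cc4cc(c3O)Oc3ccc(cc3)C[C@H]3CN(C(=O)OC(C)(C)C)[C@H](CN3C(=O)OC(C)(C)C)C4)[nH]c2c(=O)[nH]1 | intermediate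
26 | guanipiperazine A, (2S,5S) | Nc1nc2nc(-c3cc4cc(c3O)Oc3ccc(cc3)C[C@H]3CN[C@H](CN3)C4)[nH]c2c(=O)[nH]1 | target

## Step count and least certain steps

Total: 14 steps. Longest linear sequence: 14 steps, from 1; the route is fully linear, with 2, 5, 14 and 22 bought.

**Step 10 (key step).** The cycloaddition may take the reversed orientation, with the substituted alkyne carbon bonding to C6, which would close the meta-bridged 13-membered isomer. It may also be too slow at accessible temperatures, so that intermolecular cycloaddition and thermal decay of the pyrone take over. Both follow from an unactivated alkyne held on a long tether.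

Fallback, abandoning the pyrone for a copper-mediated macro-etherification onto a preformed ring B: it sets out from 4.
- Amino ester hydrochloride 6, generated as in step 3, is coupled (EDC·HCl, HOBt, iPr2NEt) with commercial N-Boc-4-iodo-L-phenylalanine to give methyl (2S)-3-[4-(benzyloxy)-3-hydroxyphenyl]-2-{[(2S)-2-[(tert-butoxycarbonyl)amino]-3-(4-iodophenyl)propanoyl]amino}propanoate F1.
- Formic acid, then heating in sec-butanol/toluene, gives through the dipeptide amine formate F2 the diketopiperazine (3S,6S)-3-{[4-(benzyloxy)-3-hydroxyphenyl]methyl}-6-[(4-iodophenyl)methyl]piperazine-2,5-dione F3.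
- BH3·THF, usable here because no alkyne is present, reduces it to 2-(benzyloxy)-5-({(2S,5S)-5-[(4-iodophenyl)methyl]piperazin-2-yl}methyl)phenol F4.
- N-(benzyloxycarbonyloxy)succinimide gives dibenzyl (2S,5S)-2-{[4-(benzyloxy)-3-hydroxyphenyl]methyl}-5-[(4-iodophenyl)methyl]piperazine-1,4-dicarboxylate F5.
- Intramolecular Ullmann etherification (CuI, N,N-dimethylglycine, Cs2CO3, 1,4-dioxane, 100 °C, high dilution) closes the diaryl ether and comes back to the route at 18.

**Step 8.** The phenoxide or carbonate may add to C6 of the bromopyrone, with ring opening or substitution at the wrong carbon, before copper inserts into the C–Br bond; the lactone is a vinylogous acylating agent. Fallback, an oxidative coupling with the pyrone as the boron partner at room temperature: from 14, borylation (bis(pinacolato)diboron, PdCl2(dppf), KOAc, 1,4-dioxane, 80 °C) gives 5-(4,4,5,5-tetramethyl-1,3,2-dioxaborolan-2-yl)-2H-pyran-2-one F6. Chan–Lam coupling of F6 with phenol 13 (Cu(OAc)2, pyridine, 4 Å molecular sieves, air, CH2Cl2, rt) comes back to the route at 15.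

**Step 12.** Formylation may be slow because the magnesium phenoxide is crowded by the neighbouring aryloxy group inside the macrocycle, leaving hydroxymethyl intermediates or unchanged phenol. Fallback, halogenation then formylation of an aryl metal: from 20, N-bromosuccinimide with catalytic iPr2NH (CH2Cl2, 0 °C) brominates the only free ortho position to give N,N'-bis(tert-butoxycarbonyl)-bromopiperazinomycin F7 (bromine ortho to the ring A phenol). NaH, then n-BuLi at −78 °C (bromine–lithium exchange on the phenoxide) and DMF give the aldehyde and come back to the route at 21.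

**Step 13.** Ring closure may stall at the hydrogen-bonded salicylidene imine, or the oxidant may attack the electron-rich aminophenol before the aminal forms. Fallback, acylation and cyclodehydration instead of oxidative condensation: from 21, Pinnick oxidation (NaClO2, NaH2PO4, 2-methylbut-2-ene, t-BuOH/H2O) gives the salicylic acid N,N'-bis(tert-butoxycarbonyl)piperazinomycin carboxylic acid F8. EDC·HCl/HOBt coupling with the 5-amino group of 22 gives the N-(2,6-diamino-4-oxo-3,4-dihydropyrimidin-5-yl) amide F9. Cyclodehydration (hexamethyldisilazane, (NH4)2SO4 cat., reflux) closes the imidazole ring and comes back to the route at 25.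

## Further compounds

F1 | step 10 | methyl (2S)-3-[4-(benzyloxy)-3-hydroxyphenyl]-2-{[(2S)-2-[(tert-butoxycarbonyl)amino]-3-(4-iodophenyl)propanoyl]amino}propanoate | COC(=O)[C@H](Cc1ccc(OCc2ccccc2)c(O)c1)NC(=O)[C@H](Cc1ccc(I)cc1)NC(=O)OC(C)(C)C
F2 | step 10 | methyl (2S)-2-{[(2S)-2-amino-3-(4-iodophenyl)propanoyl]amino}-3-[4-(benzyloxy)-3-hydroxyphenyl]propanoate formate salt | COC(=O)[C@H](Cc1ccc(OCc2ccccc2)c(O)c1)NC(=O)[C@H](Cc1ccc(I)cc1)N.OC=O
F3 | step 10 | (3S,6S)-3-{[4-(benzyloxy)-3-hydroxyphenyl]methyl}-6-[(4-iodophenyl)methyl]piperazine-2,5-dione | O=C1N[C@@H](Cc2ccc(I)cc2)C(=O)N[C@H]1Cc1ccc(OCc2ccccc2)c(O)c1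
F4 | step 10 | 2-(benzyloxy)-5-({(2S,5S)-5-[(4-iodophenyl)methyl]piperazin-2-yl}methyl)phenol | Ic1ccc(C[C@H]2CN[C@H](CN2)Cc2ccc(OCc3ccccc3)c(O)c2)cc1
F5 | step 10 | dibenzyl (2S,5S)-2-{[4-(benzyloxy)-3-hydroxyphenyl]methyl}-5-[(4-iodophenyl)methyl]piperazine-1,4-dicarboxylate | Ic1ccc(C[C@H]2CN(C(=O)OCc3ccccc3)[C@H](CN2C(=O)OCc2ccccc2)Cc2ccc(OCc3ccccc3)c(O)c2)cc1
F6 | step 8 | 5-(4,4,5,5-tetramethyl-1,3,2-dioxaborolan-2-yl)-2H-pyran-2-one | CC1(C)OB(OC1(C)C)c1ccc(=O)oc1
F7 | step 12 | N,N'-bis(tert-butoxycarbonyl)-bromopiperazinomycin (bromine ortho to the ring A phenol), (2S,5S) | Oc1c(Br)cc2cc1Oc1ccc(cc1)C[C@H]1CN(C(=O)OC(C)(C)C)[C@H](CN1C(=O)OC(C)(C)C)C2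
F8 | step 13 | N,N'-bis(tert-butoxycarbonyl)piperazinomycin carboxylic acid (CO2H ortho to the ring A phenol), (2S,5S) | OC(=O)c1cc2cc(c1O)Oc1ccc(cc1)C[C@H]1CN(C(=O)OC(C)(C)C)[C@H](CN1C(=O)OC(C)(C)C)C2
F9 | step 13 | N-(2,6-diamino-4-oxo-3,4-dihydropyrimidin-5-yl) amide of F8 | Nc1nc(N)c(NC(=O)c2cc3cc(c2O)Oc2ccc(cc2)C[C@H]2CN(C(=O)OC(C)(C)C)[C@H](CN2C(=O)OC(C)(C)C)C3)c(=O)[nH]1
A1 | alternative 1 | 14-membered macrocyclic methyl (Z)-dehydroamino ester (N-Boc, ring A O-methyl) | COc1ccc2cc1Oc1ccc(cc1)/C=C(/C(=O)OC)NC(=O)[C@@H](NC(=O)OC(C)(C)C)C2
A2 | alternative 1 | methyl 2-{[(2S)-2-[(tert-butoxycarbonyl)amino]-3-[3-(4-formylphenoxy)-4-methoxyphenyl]propanoyl]amino}-2-(dimethoxyphosphoryl)acetate | COc1ccc(C[C@H](NC(=O)OC(C)(C)C)C(=O)NC(C(=O)OC)P(=O)(OC)OC)cc1Oc1ccc(C=O)cc1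
A3 | alternative 2 | N,N'-bis(tert-butoxycarbonyl)guanipiperazine A (identical with 25) | Nc1nc2nc(-c3cc4cc(c3O)Oc3ccc(cc3)C[C@H]3CN(C(=O)OC(C)(C)C)[C@H](CN3C(=O)OC(C)(C)C)C4)[nH]c2c(=O)[nH]1
A4 | alternative 3 | macrocyclic (2S,5S)-3,6-dimethoxy-2,5-dihydropyrazine (bis-lactim ether), ring A O-methyl | COc1ccc2cc1Oc1ccc(cc1)C[C@H]1C(OC)=N[C@H](C(OC)=N1)C2
A5 | alternative 3 | (2S)-2-({4-[5-(bromomethyl)-2-methoxyphenoxy]phenyl}methyl)-3,6-dimethoxy-2,5-dihydropyrazine | COc1ccc(CBr)cc1Oc1ccc(C[C@H]2C(OC)=NCC(OC)=N2)cc1
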